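The earlier runs and the new flask were computed with made-up constants, noise included.

Work out when product overtakes anion in each flask; the leader at the end and its amount follow from that.

| setting | zeta | epsilon | alpha | alder | birch |
|---|---|---|---|---|---|
| acidic substrate | 0.40 M | 0.40 M | 0.40 M | 0.40 M | 0.40 M |
| free base | 1.2 M | 1.2 M | 1.2 M | 1.20 M | 1.20 M |
| electrophile | 0.31 M | 0.64 M | 1.1 M | 0.400 M | 1.00 M |
| protic impurity | 0.020 M | 0.020 M | 0.020 M | 0.0200 M | 0.0200 M |
| remark | run made earlier | run made earlier | run made earlier |  |  |
| time |  |  |  | 2.0 min | 2.0 min |

- zeta (time / s: product / %, anion / %, acidic substrate / %): 15.0: 3, 61, 38; 30.0: 7, 59, 32; 50.0: 9, 53, 35; 60.0: 13, 54, 28; 80.0: 12, 58, 35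
- epsilon (time / s: product / %, anion / %, acidic substrate / %): 15.0: 9, 63, 32; 30.0: 5, 57, 30; 50.0: 13, 50, 32; 60.0: 18, 51, 28; 80.0: 20, 52, 31
- alpha (time / s: product / %, anion / %, acidic substrate / %): 15.0: 9, 53, 34; 30.0: 12, 54, 31; 50.0: 18, 48, 31; 60.0: 22, 47, 32; 80.0: 28, 45, 30

(readings scatter by 2 percentage points)

1. which of these there is most of at the end, counted by the acidic substrate in it, alder (product / acidic substrate / anion)
2. which of these there is most of at the end, counted by the acidic substrate in it, birch (product / acidic substrate / anion)
3. amount of the one of these that there is most of at the end, in percent of the acidic substrate charged, alder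
4. amount of the one of these that there is most of at the end, in percent of the acidic substrate charged, birch

- what was read earlier has a scatter of 2 percentage points, one standard deviation

1. First instants. By the first reading of the alpha run, at 15.0 s, anion stands at 53% beside acidic substrate at 34% and product at 9%. Proton transfer to the free base is quick on this scale, and anion leads product by 44 percentage points.

2. Middle. By 80.0 s in alpha, acidic substrate has drifted to 30%, anion has sunk to 45% and product has climbed to 28%, so the gap is 17 points. In the zeta run, with [electrophile] at 0.31 M, the gap goes from 58 points to 46 points, so it closes more slowly than in alpha.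

3. End. Alpha's readings give 2.02 min as its estimated crossing time, the time of the last reading plus the gap left divided by the gap's closing rate between first and last reading. Zeta's readings give an estimate of 5.49 min, far beyond the asked 2.0 min, and alder, at 0.400 M, lies nearer zeta than alpha, so my call for alder is anion. Birch, at 1.00 M, has less electrophile than alpha, so its crossing should come after 2.02 min, and my call is anion again, narrowly.

4. Amounts. Straight anion lines carried to 2.0 min give 56.2% for zeta, 45.2% for epsilon and 40.1% for alpha. I place alder between the first two and birch between the last two.

5. The forecast says anion at 48% for alder and product at 38% for birch, which it calls “nearly a tie”, and on birch it parts from my call.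

6. Result. Alder gives anion at 50.7% with product at 17.9%; birch gives anion at 42.8% with product at 29.0%.

    acidic substrate + free base ⇌ protonated base + anion, settled at all times (K = 0.490)
    protic impurity + free base → quenched reagent (k = 0.215 M⁻¹ s⁻¹)
    2 electrophile → homo dimer (k = 0.0152 M⁻¹ s⁻¹)
    electrophile + anion → product (k = 0.0118 M⁻¹ s⁻¹)

7. Neither flask is at rest at 2.0 min: electrophile stands at 32.5% of its charge in alder and 18.2% in birch. A straight line through birch's gap at 1.00 min and 2.00 min reaches zero at 3.05 min, later than alpha's estimated 2.02 min; that is an estimate, not a crossing seen in birch, and what stands is that at 20.0 min birch holds product 47.6% over anion 30.3%. The same line puts alder at 5.14 min, but alder does not keep to it: at 20.0 min alder's electrophile is at 1.44% of its charge, and product 35.0% remains below anion 38.7%.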